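**Retrosynthetic overview**

1. The (Z)-γ-keto enoate side chain (C12–C15) is unmasked last from a 2-alkyl-3-methylfuran (singlet oxygen, then methylation of the carboxyl). The furan is joined to C11 by Negishi coupling, and the two angelates are placed one after the other on a 2α,3α-diol (equatorial 2α-hydroxyl first).
2. The C17 aldehyde comes from allylic oxidation of the C8 methyl. C11 and the C9 stereocentre come from methylenation of a C9 ketone and α-face hydroboration. The diol comes from OsO4 on a C2=C3 alkene.
3. Ring B is taken intact from (R)-carvone: it supplies the C5 stereocentre, the C9 ketone, C7=C8 with its methyl (C17), and the isopropenyl group (C4 with one methyl). Ring A is then closed in one flask by a (3+3) annulation with (Z)-3-bromo-1-iodopropene: C1–C10 by enolate alkylation, C3–C4 by 6-exo reductive Heck cyclisation.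
4. Enabling feature: C10 and C4 are both bonded to C5. In 6-methylcarvone, C10 is the enolisable α′-carbon of the C9 carbonyl and C4 is the internal carbon of the 1,1-disubstituted isopropenyl alkene, so a C1–C2=C3 unit can bridge them; the alkene CH2 becomes the second C4 methyl.
5. Ring order: ring B (from the chiral pool), then ring A (step 4).

Key step: step 4

Remarks on the chemistry: labdane numbering is used (ring A = C1–C5 and C10; ring B = C5–C10; C17 = carbon on C8; C11–C16 = side chain on C9). Compound 6 is drawn as the trans isomer; its C6 epimer converges on the same enolate. Compound 25 is a mixture of epimers at the lactol carbon, in equilibrium with the open keto acid.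

**Route**

Step 1
Reactants: 1 ethyl (Z)-3-iodoprop-2-enoate
Product: 2 (Z)-3-iodoprop-2-en-1-ol
Conditions: iBu2AlH, CH2Cl2, −78 to 0 °C
Reagents that add atoms: none
Why: Ester-to-alcohol reduction with iBu2AlH at low temperature should leave the C–I bond and the Z alkene geometry untouched.

Step 2
Reactants: 2 (Z)-3-iodoprop-2-en-1-ol
Product: 3 (Z)-3-bromo-1-iodoprop-1-ene
Conditions: CBr4, PPh3, CH2Cl2, 0 °C
Reagents that add atoms: tetrabromomethane BrC(Br)(Br)Br
Why: Appel bromination replaces the primary allylic hydroxyl by bromide through SN2 displacement of the oxyphosphonium group without touching the (Z)-iodoalkene.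

Step 3
Reactants: 4 (R)-(−)-carvone
Product: 6 (5R,6S)-2,6-dimethyl-5-(prop-1-en-2-yl)cyclohex-2-en-1-one (trans-6-methylcarvone), via lithium dienolate 5 (not isolated)
Conditions: LiN(iPr)2, THF, −78 °C; MeI, −78 to 0 °C
Reagents that add atoms: iodomethane CI
Why: Kinetic α′-deprotonation gives the cross-conjugated dienolate, which is methylated preferentially trans to the C5 isopropenyl group, and the configuration at C6 is of no consequence because this centre is planarised again in step 4.

Step 4
Reactants: 6 (5R,6S)-2,6-dimethyl-5-(prop-1-en-2-yl)cyclohex-2-en-1-one; 3 (Z)-3-bromo-1-iodoprop-1-ene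
Product: 9 (4aS,8aS)-2,5,5,8a-tetramethyl-4a,5,8,8a-tetrahydronaphthalen-1(4H)-one, via lithium dienolate 7 (not isolated), via C-allylated alkenyl iodide 8 (not isolated)
Conditions: LiN(iPr)2, THF, −78 °C; 3, −78 to 0 °C; then DMF, Pd(OAc)2 (10 mol %), PPh3, HCO2Na, Et4NCl, 80 °C, same flask
Reagents that add atoms: none
Why: Kinetic deprotonation of 6 at C10 (the α′-carbon of the C9 ketone) gives the cross-conjugated lithium dienolate 7, which is C-alkylated by the allylic bromide 3 in an SN2 reaction on the face opposite to the C5 isopropenyl group, forming the C1–C10 bond and the C10 quaternary centre (10β-methyl) while the Z-iodoalkene passes unchanged into 8. In the same flask zerovalent palladium (from Pd(OAc)2 and PPh3) inserts into the C3–I bond, the (Z)-alkenylpalladium adds across the isopropenyl C=C so that C3 bonds to the internal carbon C4, and the resulting neopentyl-type alkylpalladium, which has no β-hydrogen, is reduced by formate with loss of CO2, turning the former =CH2 into the second C4 methyl. The closest known reaction types are the sequential, trans-selective α-alkylation of carvone enolates and the intramolecular reductive Heck cyclisation (carbopalladation with hydride capture) that builds methyl-bearing quaternary carbons. Ring A closes in the 6-exo-trig mode and keeps the C2=C3 double bond exactly where the diol is needed. The only new stereocentre, C10, is controlled by the C5 stereocentre of carvone (alkylation anti to isopropenyl), which also fixes the trans ring fusion, and C4 carries two methyl groups. The step needs α′- over γ-deprotonation (kinetic amide base), retention of the Z geometry (direct SN2 and not a π-allyl path, which is why the catalyst is added only after the alkylation) and 6-exo over 7-endo insertion (three-atom tether), and sparingly soluble formate keeps hydride capture slower than the cyclisation.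

Step 5
Reactants: 9 (4aS,8aS)-2,5,5,8a-tetramethyl-4a,5,8,8a-tetrahydronaphthalen-1(4H)-one
Product: 10 (4aS,6S,7R,8aS)-6,7-dihydroxy-2,5,5,8a-tetramethyl-4a,5,6,7,8,8a-hexahydronaphthalen-1(4H)-one (2α,3α-diol)
Conditions: OsO4 (2 mol %), N-methylmorpholine N-oxide, acetone/H2O, 0 °C to rt
Reagents that add atoms: osmium tetroxide O=[Os](=O)(=O)=O (catalytic oxygen carrier); N-methylmorpholine N-oxide C[N+]1([O-])CCOCC1; water O
Why: Upjohn dihydroxylation adds both oxygens syn to the electron-rich C2=C3 alkene from the α face, because the β face is screened by the axial C10 and C4β methyl groups, and leaves the electron-poor C7=C8 enone alone, which sets C2 and C3.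

Step 6
Reactants: 10 (2α,3α-diol)
Product: 11 2α,3α-O-isopropylidene acetal of 10
Conditions: Me2C(OMe)2, pyridinium p-toluenesulfonate (cat.), CH2Cl2, rt
Reagents that add atoms: 2,2-dimethoxypropane COC(C)(C)OC
Why: Acid-catalysed transacetalisation closes the five-membered isopropylidene acetal on the cis-diol and masks both hydroxyls for the basic and organoborane steps that follow.

Step 7
Reactants: 11 2α,3α-O-isopropylidene acetal of 10
Product: 12 9-methylene compound (C9=C11H2 in place of C9=O; 7,9(11)-diene)
Conditions: Ph3PCH3Br, KOtBu, toluene, 90 °C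
Reagents that add atoms: methyltriphenylphosphonium bromide C[P+](c1ccccc1)(c1ccccc1)c1ccccc1.[Br-]
Why: Wittig methylenation with Ph3P=CH2 at elevated temperature, as used for hindered ketones, converts the C9 carbonyl into the exocyclic C9=C11 alkene without touching a stereocentre.

Step 8
Reactants: 12 9-methylene compound
Product: 14 9β-(iodomethyl) compound (9α-H; C7=C8 with C8 methyl; acetonide), via B-alkyl-9-BBN adduct 13 (not isolated)
Conditions: 9-BBN, THF, 0 °C to rt; then NaOMe, MeOH, I2, 0 °C
Reagents that add atoms: iodine [I][I]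
Why: 9-BBN adds to the terminal C11 of the exocyclic alkene from the α face, anti to the axial C10 methyl, which places hydrogen on C9α and sets C9, and iodinolysis of the methoxyborate replaces boron on the primary carbon by iodine, while the trisubstituted C7=C8 is too hindered for 9-BBN.

Step 9
Reactants: 14 9β-(iodomethyl) compound
Product: 15 7-en-17-al (C8–CHO in place of C8–CH3)
Conditions: SeO2, 1,4-dioxane, 80 °C
Reagents that add atoms: selenium dioxide O=[Se]=O
Why: Riley allylic oxidation (ene reaction, then [2,3]-sigmatropic shift) attacks the only alkene and oxidises on its more substituted end with the usual preference for CH3 over CH, so the C17 methyl and not C9–H should be taken to the conjugated aldehyde.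

Step 10
Reactants: 15 7-en-17-al
Product: 16 2α,3α-diol of 15
Conditions: HCl (1 M, aq.), THF, rt
Reagents that add atoms: none
Why: Aqueous acid hydrolyses the isopropylidene acetal to the free cis-diol while the enal and the primary iodide are inert.

Step 11
Reactants: 16 2α,3α-diol of 15; 17 angelic acid
Product: 18 2α-mono(angelate) of 16 (3α-hydroxyl free)
Conditions: 17 (1 equiv), 2,4,6-trichlorobenzoyl chloride, Et3N, toluene, rt; then 16, toluene, rt to 40 °C
Reagents that add atoms: none
Why: Yamaguchi-type esterification through the mixed anhydride in toluene without a nucleophilic catalyst should acylate only the equatorial 2α-hydroxyl, because the axial 3α-hydroxyl is flanked by the C4 gem-dimethyl group and reacts only under forcing conditions, and the Z (angelate) geometry is kept.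

Step 12
Reactants: 18 2α-mono(angelate) of 16; 17 angelic acid
Product: 19 2α,3α-bis(angelate) of 16
Conditions: 17 (excess), 2,4,6-trichlorobenzoyl chloride, Et3N, toluene, rt; then 18, toluene, 80 °C
Reagents that add atoms: none
Why: The same Yamaguchi-type mixed-anhydride esterification, with excess reagent at 80 °C, should force acylation of the hindered axial 3α-hydroxyl while keeping the Z geometry, which carbodiimide and 4-dimethylaminopyridine methods tend to scramble, and a 2-to-3 acyl shift would be harmless because both esters are the same.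

Step 13
Reactants: 20 3-methylfuran
Product: 21 2-bromo-3-methylfuran
Conditions: N-bromosuccinimide, DMF, 0 °C
Reagents that add atoms: N-bromosuccinimide O=C1CCC(=O)N1Br
Why: Electrophilic bromination of the furan occurs at C2, the α-position activated by the adjacent methyl group, and the labile bromide is used at once.

Step 14
Reactants: 19 2α,3α-bis(angelate) of 16; 21 2-bromo-3-methylfuran
Product: 23 11-(3-methylfuran-2-yl) compound, via alkylzinc iodide 22 (not isolated)
Conditions: Zn, LiCl, THF, 30 °C; then 21, Pd(OAc)2 (5 mol %), SPhos, THF, rt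
Reagents that add atoms: none
Why: Zinc insertion into the primary C–I bond gives an alkylzinc iodide that tolerates the enal and the esters, and Negishi coupling with the 2-bromofuran forms the C11–furan bond without touching C9.

Step 15
Reactants: 23 11-(3-methylfuran-2-yl) compound
Product: 25 γ-hydroxybutenolide (5-hydroxy-4-methyl-5-substituted furan-2(5H)-one), via furan endoperoxide 24 (not isolated)
Conditions: O2, visible light, tetraphenylporphyrin (cat.), iPr2NEt, CH2Cl2, −78 °C
Reagents that add atoms: oxygen O=O
Why: Singlet oxygen adds [4+2] to the electron-rich furan and the amine triggers a Kornblum–DeLaMare fragmentation through the only bridgehead hydrogen, which gives the ring form of the (Z)-4-oxo-enoic acid with the C13=C14 geometry fixed by the ring, while the electron-poor angelate and enal alkenes do not react.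

Step 16
Reactants: 25 γ-hydroxybutenolide
Product: 26 methyl (13Z)-2α,3α-bis[(Z)-2-methylbut-2-enoyloxy]-12,17-dioxolabda-7,13-dien-15-oate (target)
Conditions: Me3SiCHN2, MeOH/toluene, 0 °C
Reagents that add atoms: (trimethylsilyl)diazomethane C[Si](C)(C)C=[N+]=[N-]
Why: The pseudo-acid is in equilibrium with the open (Z)-keto acid, whose carboxyl is methylated by the diazoalkane to the normal methyl ester with the Z alkene retained.

**Compound list**

1 | ethyl (Z)-3-iodoprop-2-enoate | CCOC(=O)/C=C\I | starting material
2 | (Z)-3-iodoprop-2-en-1-ol | OC/C=C\I | intermediate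
3 | (Z)-3-bromo-1-iodoprop-1-ene | BrC/C=C\I | intermediate
4 | (R)-(−)-carvone, (5R)-2-methyl-5-(prop-1-en-2-yl)cyclohex-2-en-1-one | CC(=C)[C@@H]1CC=C(C)C(=O)C1 | starting material
5 | lithium dienolate of 4 (cross-conjugated, O–C1=C6) | [Li+].[O-]C1=C[C@H](C(C)=C)CC=C1C | intermediate
6 | (5R,6S)-2,6-dimethyl-5-(prop-1-en-2-yl)cyclohex-2-en-1-one (trans-6-methylcarvone) | C[C@@H]1C(=O)C(C)=CC[C@H]1C(C)=C | intermediate
7 | lithium dienolate of 6 | [Li+].[O-]C1=C(C)[C@H](C(C)=C)CC=C1C | intermediate
8 | (5S,6S)-6-[(2Z)-3-iodoprop-2-en-1-yl]-2,6-dimethyl-5-(prop-1-en-2-yl)cyclohex-2-en-1-one | I/C=C\C[C@]1(C)C(=O)C(C)=CC[C@H]1C(C)=C | intermediate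
9 | (4aS,8aS)-2,5,5,8a-tetramethyl-4a,5,8,8a-tetrahydronaphthalen-1(4H)-one (trans-fused; C2=C3 in ring A, 7-en-9-one in ring B; 5α-H, 10β-CH3) | C1=CC[C@]2(C)C(=O)C(C)=CC[C@H]2C1(C)C | intermediate
10 | (4aS,6S,7R,8aS)-6,7-dihydroxy-2,5,5,8a-tetramethyl-4a,5,6,7,8,8a-hexahydronaphthalen-1(4H)-one (2α,3α-diol) | O[C@@H]1[C@H](O)C[C@]2(C)C(=O)C(C)=CC[C@H]2C1(C)C | intermediate
11 | 2α,3α-O-isopropylidene acetal of 10 | CC1(C)O[C@@H]2[C@H](O1)C[C@]3(C)C(=O)C(C)=CC[C@H]3C2(C)C | intermediate
12 | 9-methylene compound (acetonide; 7,9(11)-diene) | CC1(C)O[C@@H]2[C@H](O1)C[C@]3(C)C(=C)C(C)=CC[C@H]3C2(C)C | intermediate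
13 | B-alkyl-9-BBN adduct (9α-H, 9β-CH2–B; acetonide; 7-ene) | CC1(C)O[C@@H]2[C@H](O1)C[C@]3(C)[C@@H](CB4C5CCCC4CCC5)C(C)=CC[C@H]3C2(C)C | intermediate
14 | 9β-(iodomethyl) compound (acetonide; 5α-H, 9α-H, 10β-CH3; 7-ene with C8 methyl) | CC1(C)O[C@@H]2[C@H](O1)C[C@]3(C)[C@@H](CI)C(C)=CC[C@H]3C2(C)C | intermediate
15 | 9β-(iodomethyl)-7-en-17-al (acetonide) | CC1(C)O[C@@H]2[C@H](O1)C[C@]3(C)[C@@H](CI)C(C=O)=CC[C@H]3C2(C)C | intermediate
16 | 2α,3α-dihydroxy-9β-(iodomethyl)-7-en-17-al | O[C@@H]1[C@H](O)C[C@]2(C)[C@@H](CI)C(C=O)=CC[C@H]2C1(C)C | intermediate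
17 | angelic acid, (Z)-2-methylbut-2-enoic acid | C/C=C(/C)C(=O)O | starting material
18 | 2α-(angeloyloxy)-3α-hydroxy-9β-(iodomethyl)-7-en-17-al | O[C@@H]1[C@H](OC(=O)/C(C)=C\C)C[C@]2(C)[C@@H](CI)C(C=O)=CC[C@H]2C1(C)C | intermediate
19 | 2α,3α-bis(angeloyloxy)-9β-(iodomethyl)-7-en-17-al | C/C=C(/C)C(=O)O[C@@H]1[C@H](OC(=O)/C(C)=C\C)C[C@]2(C)[C@@H](CI)C(C=O)=CC[C@H]2C1(C)C | intermediate
20 | 3-methylfuran | Cc1ccoc1 | starting material
21 | 2-bromo-3-methylfuran | Cc1ccoc1Br | intermediate
22 | alkylzinc iodide from 19 (C11–ZnI) | C/C=C(/C)C(=O)O[C@@H]1[C@H](OC(=O)/C(C)=C\C)C[C@]2(C)[C@@H](C[Zn]I)C(C=O)=CC[C@H]2C1(C)C | intermediate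
23 | 2α,3α-bis(angeloyloxy)-11-(3-methylfuran-2-yl)-7-en-17-al | C/C=C(/C)C(=O)O[C@@H]1[C@H](OC(=O)/C(C)=C\C)C[C@]2(C)[C@@H](Cc3occc3C)C(C=O)=CC[C@H]2C1(C)C | intermediate
24 | furan endoperoxide of 23 (2,3,7-trioxabicyclo[2.2.1]hept-5-ene) | C/C=C(/C)C(=O)O[C@@H]1[C@H](OC(=O)/C(C)=C\C)C[C@]2(C)[C@@H](CC34OOC(O3)C=C4C)C(C=O)=CC[C@H]2C1(C)C | intermediate
25 | γ-hydroxybutenolide (5-hydroxy-4-methyl-furan-2(5H)-one attached through C5 to C11; epimers at the lactol carbon) | C/C=C(/C)C(=O)O[C@@H]1[C@H](OC(=O)/C(C)=C\C)C[C@]2(C)[C@@H](CC3(O)OC(=O)C=C3C)C(C=O)=CC[C@H]2C1(C)C | intermediate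
26 | methyl (13Z)-2α,3α-bis[(Z)-2-methylbut-2-enoyloxy]-12,17-dioxolabda-7,13-dien-15-oate | C/C=C(/C)C(=O)O[C@@H]1[C@H](OC(=O)/C(C)=C\C)C[C@]2(C)[C@@H](CC(=O)/C(C)=C\C(=O)OC)C(C=O)=CC[C@H]2C1(C)C | target

**Step count and risks**

Total step count: 16. Longest linear sequence: 14 steps (steps 1, 2, 4 to 12 and 14 to 16, from ethyl (Z)-3-iodoprop-2-enoate).

Steps most likely to fail:

Step 4 (annulation). The hindered tertiary enolate may be alkylated incompletely. In the palladium stage, hydride capture may overtake the 6-exo insertion (loss of iodine without ring closure), or the neopentyl-palladium species may rearrange through a 3-exo insertion. Fallback, from 6 back to 9, closing C3–C4 by a cation instead of a carbopalladation: commercial 3-(trimethylsilyl)prop-2-yn-1-ol is semi-hydrogenated (H2, Pd/CaCO3 poisoned with Pb(OAc)2, quinoline) to (Z)-3-(trimethylsilyl)prop-2-en-1-ol F1 and brominated (CBr4, PPh3) to (Z)-(3-bromoprop-1-en-1-yl)trimethylsilane F2. The enolate 7 of 6 is alkylated with F2 (LiN(iPr)2, THF, −78 to 0 °C) to give (5S,6S)-2,6-dimethyl-5-(prop-1-en-2-yl)-6-[(2Z)-3-(trimethylsilyl)prop-2-en-1-yl]cyclohex-2-en-1-one F3. Hydrogen-atom transfer with radical–polar crossover (Co(C16H14N2O2), the salen complex of divalent cobalt, 1-fluoro-2,4,6-trimethylpyridinium tetrafluoroborate, PhSiH3) then turns the isopropenyl group into the C4 cation. The (Z)-vinylsilane traps it at C3 by ipso-substitution, which should give 9 with the same C2=C3 alkene.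

Step 9 (allylic oxidation). The ene step may choose C6 or C9 instead of C17; the oxidation may stop at the alcohol; the acetonide may be lost in the acidic medium; the C–I bond may be attacked. Fallback, from 12 back to 15, using allylic deprotonation instead of an ene reaction and with no halide present during the oxidation: hydroboration of 12 with 9-BBN as in step 8 (through 13) but with NaOH/H2O2 work-up should give the C11 alcohol F4, and TBSCl/imidazole gives the silyl ether F5. n-BuLi/KOtBu metalates the C8 methyl (the kinetically preferred allylic CH3), B(OMe)3 traps the allylpotassium at its primary terminus, and NaOH/H2O2 gives the C17 allylic alcohol F6. MnO2 oxidises it to the enal F7. Ph3PBr2 converts the silyl ether directly into the bromide F8, so that a free C11 hydroxyl, which would close a lactol onto the C17 aldehyde, never appears. NaI in acetone (Finkelstein exchange) returns the route to 15.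

Step 12 (angeloylation of the hindered 3α-hydroxyl). Acylation of the axial hydroxyl next to the gem-dimethyl carbon may stay incomplete, and the forcing conditions may isomerise angelate to tiglate. Fallback, from 14 back to 19, building the Z alkenes on the ester by olefination before the aldehyde exists: hydrolysis of 14 (HCl, aq. THF) gives the diol iodide F9. Esterification with 2-[bis(2,2,2-trifluoroethoxy)phosphoryl]propanoic acid (dicyclohexylcarbodiimide, 4-dimethylaminopyridine) gives the bis(phosphonopropionate) F10. Still–Gennari olefination with acetaldehyde (KN(SiMe3)2, 18-crown-6, THF, −78 °C) should give the bis-angelate F11 with kinetic Z selectivity. SeO2 oxidation of the C8 methyl as in step 9 then gives 19.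

Further compounds
F1 | step 4 | (Z)-3-(trimethylsilyl)prop-2-en-1-ol | C[Si](C)(C)/C=C\CO
F2 | step 4 | (Z)-(3-bromoprop-1-en-1-yl)trimethylsilane | C[Si](C)(C)/C=C\CBr
F3 | step 4 | (5S,6S)-2,6-dimethyl-5-(prop-1-en-2-yl)-6-[(2Z)-3-(trimethylsilyl)prop-2-en-1-yl]cyclohex-2-en-1-one | C[Si](C)(C)/C=C\C[C@]1(C)C(=O)C(C)=CC[C@H]1C(C)=C
F4 | step 9 | 9β-(hydroxymethyl) compound (acetonide; 9α-H; 7-ene with C8 methyl) | CC1(C)O[C@@H]2[C@H](O1)C[C@]3(C)[C@@H](CO)C(C)=CC[C@H]3C2(C)C
F5 | step 9 | tert-butyldimethylsilyl ether of F4 | CC1(C)O[C@@H]2[C@H](O1)C[C@]3(C)[C@@H](CO[Si](C)(C)C(C)(C)C)C(C)=CC[C@H]3C2(C)C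
F6 | step 9 | C17 allylic alcohol (C8–CH2OH; C11 silyl ether) | CC1(C)O[C@@H]2[C@H](O1)C[C@]3(C)[C@@H](CO[Si](C)(C)C(C)(C)C)C(CO)=CC[C@H]3C2(C)C
F7 | step 9 | 7-en-17-al with C11 silyl ether | CC1(C)O[C@@H]2[C@H](O1)C[C@]3(C)[C@@H](CO[Si](C)(C)C(C)(C)C)C(C=O)=CC[C@H]3C2(C)C
F8 | step 9 | 9β-(bromomethyl)-7-en-17-al (acetonide) | CC1(C)O[C@@H]2[C@H](O1)C[C@]3(C)[C@@H](CBr)C(C=O)=CC[C@H]3C2(C)C
F9 | step 12 | 2α,3α-dihydroxy-9β-(iodomethyl) compound (7-ene with C8 methyl) | O[C@@H]1[C@H](O)C[C@]2(C)[C@@H](CI)C(C)=CC[C@H]2C1(C)C
F10 | step 12 | 2α,3α-bis{2-[bis(2,2,2-trifluoroethoxy)phosphoryl]propanoate} of F9 | CC(C(=O)O[C@@H]1[C@H](OC(=O)C(C)P(=O)(OCC(F)(F)F)OCC(F)(F)F)C[C@]2(C)[C@@H](CI)C(C)=CC[C@H]2C1(C)C)P(=O)(OCC(F)(F)F)OCC(F)(F)F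
F11 | step 12 | 2α,3α-bis(angelate) of F9 | C/C=C(/C)C(=O)O[C@@H]1[C@H](OC(=O)/C(C)=C\C)C[C@]2(C)[C@@H](CI)C(C)=CC[C@H]2C1(C)C
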